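**Plan**

- Ring numbering used: C1 formyl, C2 and C3 hydroxyl, C4 H, C5 side chain, C6 hydroxyl; chain C1' (benzylic) to C12' (carboxyl). The ring carries a para oxygen pair at C3/C6, and its C4(H)–C5(chain) edge maps onto a terminal alkyne. That is what allows a carbene–alkyne–CO benzannulation.
- Retrosynthesis, ring: the C3–C4, C5–C6 and C6–C1 bonds are cut. This gives a chain-bearing terminal alkyne, one CO (C6 and its oxygen), and a methoxy(dioxinyl)carbene of chromium whose 4H-1,3-dioxin ring holds the C2 oxygen and the future formyl carbon.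
- Retrosynthesis, chain: the propargylic bond next to C1' is cut to trimethylsilylacetylene and a C15 allylic bromide, which comes from (2E,6E)-farnesol by oxidation of its far terminus.
- Forward order: the chain is built first (steps 1–10), then the carbene (steps 11–14). The only ring of the target closes in step 15, and the ring substituents are unmasked in steps 16–19.
- The dioxin is used as its acetone ketal (2,2-dimethyl) rather than the formaldehyde acetal, so that it opens in dilute acid next to the skipped diene.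
- Stereochemistry: both chain E-alkenes are those of farnesol. The (S)-centre at C11' comes from Ru/(S)-H8-BINAP hydrogenation of the (E)-2-methyl-2-enoic acid and is not touched afterwards.

Key step: step 15

Assumption: with Ru(OAc)2[(S)-H8-BINAP] the (E)-2-methyl-2-enoic acid 5 is taken to follow the tiglic acid precedent and give the (S)-acid; if the sense proved opposite, the (R)-ligand would be used.

**Route**

Step 1
Reactants: 1 (2E,6E)-farnesol
Product: 2 (2E,6E)-farnesyl acetate
Conditions: Ac2O, pyridine, DMAP (cat.), CH2Cl2, 0 °C to rt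
Reagents that add atoms: acetic anhydride, CC(=O)OC(C)=O
Why: DMAP-catalysed acetylation of the primary allylic alcohol; the acetate also deactivates the 2,3-alkene towards the allylic oxidation that follows.

Step 2
Reactants: 2 (2E,6E)-farnesyl acetate
Product: 3 (2E,6E,10E)-12-hydroxy-3,7,11-trimethyldodeca-2,6,10-trien-1-yl acetate
Conditions: SeO2 (cat.), t-BuOOH, salicylic acid (cat.), CH2Cl2, rt
Reagents that add atoms: tert-butyl hydroperoxide, CC(C)(C)OO (oxygen delivered through selenium dioxide, O=[Se]=O)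
Why: Riley-type allylic oxidation (ene reaction, then [2,3]-sigmatropic shift) should attack the (E)-methyl group of the terminal, most electron-rich trisubstituted alkene and give the (E)-allylic alcohol, as is well known for farnesyl acetate.

Step 3
Reactants: 3 (2E,6E,10E)-12-hydroxy-3,7,11-trimethyldodeca-2,6,10-trien-1-yl acetate
Product: 4 (2E,6E,10E)-3,7,11-trimethyl-12-oxododeca-2,6,10-trien-1-yl acetate
Conditions: activated MnO2, CH2Cl2, rt
Reagents that add atoms: none
Why: MnO2 oxidation of a primary allylic alcohol to the enal, with the alkene geometry retained and the acetate untouched.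

Step 4
Reactants: 4 (2E,6E,10E)-3,7,11-trimethyl-12-oxododeca-2,6,10-trien-1-yl acetate
Product: 5 (2E,6E,10E)-12-(acetyloxy)-2,6,10-trimethyldodeca-2,6,10-trienoic acid
Conditions: NaClO2, NaH2PO4, 2-methyl-2-butene, t-BuOH/H2O, 0 °C to rt
Reagents that add atoms: sodium chlorite, [Na+].[O-]Cl=O
Why: Pinnick oxidation of the enal to the acid under buffered conditions; excess 2-methyl-2-butene traps HOCl so that the chain alkenes survive.

Step 5
Reactants: 5 (2E,6E,10E)-12-(acetyloxy)-2,6,10-trimethyldodeca-2,6,10-trienoic acid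
Product: 6 (2S,6E,10E)-12-(acetyloxy)-2,6,10-trimethyldodeca-6,10-dienoic acid
Conditions: H2 (about 2 atm), Ru(OAc)2[(S)-H8-BINAP] (1 mol %), MeOH, 20 °C
Reagents that add atoms: none
Why: Noyori asymmetric hydrogenation: the acid binds the divalent ruthenium as a carboxylate, so only the conjugated 2,3-alkene is reduced, and the (S)-ligand should fix C2 as S; the isolated trisubstituted alkenes and the allylic acetate are not substrates.

Step 6
Reactants: 6 (2S,6E,10E)-12-(acetyloxy)-2,6,10-trimethyldodeca-6,10-dienoic acid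
Product: 7 methyl (2S,6E,10E)-12-(acetyloxy)-2,6,10-trimethyldodeca-6,10-dienoate
Conditions: MeI, K2CO3, DMF, rt
Reagents that add atoms: iodomethane, CI
Why: SN2 O-methylation of the potassium carboxylate; carbonate is too weak a base to enolise the ester at C2 or to cleave the acetate in DMF.

Step 7
Reactants: 7 methyl (2S,6E,10E)-12-(acetyloxy)-2,6,10-trimethyldodeca-6,10-dienoate
Product: 8 methyl (2S,6E,10E)-12-hydroxy-2,6,10-trimethyldodeca-6,10-dienoate
Conditions: K2CO3 (cat.), MeOH, rt
Reagents that add atoms: none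
Why: Base-catalysed transesterification removes the acetate; the methyl ester only exchanges with the solvent and the C2 centre is not epimerised at room temperature.

Step 8
Reactants: 8 methyl (2S,6E,10E)-12-hydroxy-2,6,10-trimethyldodeca-6,10-dienoate
Product: 9 methyl (2S,6E,10E)-12-bromo-2,6,10-trimethyldodeca-6,10-dienoate
Conditions: CBr4, PPh3, CH2Cl2, 0 °C; used without storage
Reagents that add atoms: tetrabromomethane, BrC(Br)(Br)Br
Why: Appel reaction turns the primary allylic alcohol into the bromide under neutral conditions, without allylic transposition at this temperature.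

Step 9
Reactants: 9 methyl (2S,6E,10E)-12-bromo-2,6,10-trimethyldodeca-6,10-dienoate; 10 trimethylsilylacetylene
Product: 11 methyl (2S,6E,10E)-2,6,10-trimethyl-14-(trimethylsilyl)tetradeca-6,10-dien-13-ynoate
Conditions: CuI (10 mol %), K2CO3, n-Bu4NCl, DMF, rt, argon
Reagents that add atoms: none
Why: Copper-catalysed allylic alkynylation (SN2 substitution of the primary allylic bromide by the copper acetylide under phase-transfer conditions) should give the linear 1,4-enyne with the E geometry kept, under conditions mild enough for the ester.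

Step 10
Reactants: 11 methyl (2S,6E,10E)-2,6,10-trimethyl-14-(trimethylsilyl)tetradeca-6,10-dien-13-ynoate
Product: 12 methyl (2S,6E,10E)-2,6,10-trimethyltetradeca-6,10-dien-13-ynoate
Conditions: K2CO3 (cat.), MeOH, 0 °C to rt
Reagents that add atoms: none
Why: Base-catalysed protodesilylation of the alkynylsilane; the conditions are too mild to isomerise the skipped enyne to an allene.

Step 11
Reactants: 13 2,2-dimethyl-1,3-dioxan-5-one
Product: 14 2,2-dimethyl-1,3-dioxan-5-ol
Conditions: NaBH4, MeOH, 0 °C
Reagents that add atoms: none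
Why: Hydride reduction of the ketone to the secondary alcohol; the carbinol carbon lies on a mirror plane, so no stereocentre arises.

Step 12
Reactants: 14 2,2-dimethyl-1,3-dioxan-5-ol
Product: 15 2,2-dimethyl-1,3-dioxan-5-yl 4-methylbenzenesulfonate
Conditions: TsCl, Et3N, DMAP (cat.), CH2Cl2, 0 °C to rt
Reagents that add atoms: 4-methylbenzenesulfonyl chloride, Cc1ccc(cc1)S(=O)(=O)Cl
Why: Sulfonylation of the secondary alcohol gives a crystalline leaving-group derivative under basic conditions that keep the ketal intact.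

Step 13
Reactants: 15 2,2-dimethyl-1,3-dioxan-5-yl 4-methylbenzenesulfonate
Product: 16 2,2-dimethyl-4H-1,3-dioxin
Conditions: KOtBu, DMSO, rt; product distilled from the mixture
Reagents that add atoms: none
Why: E2 elimination of a beta-alkoxy sulfonate to an enol ether, as known for glycerol 2-sulfonates; the two beta positions are equivalent, so a single alkene results.

Step 14
Reactants: 16 2,2-dimethyl-4H-1,3-dioxin; 17 chromium hexacarbonyl Cr(CO)6
Product: 20 pentacarbonyl[(2,2-dimethyl-4H-1,3-dioxin-6-yl)(methoxy)methylidene]chromium, via 6-lithiodioxin 18 (not isolated), via lithium acylchromate 19 (not isolated)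
Conditions: s-BuLi, THF, −78 °C; Cr(CO)6, −78 °C to 0 °C; solvent exchange, MeOTf, CH2Cl2, 0 °C
Reagents that add atoms: methyl trifluoromethanesulfonate, COS(=O)(=O)C(F)(F)F
Why: Fischer carbene synthesis: alpha-lithiation of the cyclic enol ether (as for dihydropyran and 4H-1,3-dioxin) gives a vinyllithium that adds to a CO ligand of the zerovalent chromium carbonyl, and the acyl chromate is O-methylated by the hard electrophile MeOTf.

Step 15
Reactants: 12 methyl (2S,6E,10E)-2,6,10-trimethyltetradeca-6,10-dien-13-ynoate; 20 pentacarbonyl[(2,2-dimethyl-4H-1,3-dioxin-6-yl)(methoxy)methylidene]chromium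
Product: 22 methyl (2S,6E,10E)-12-(5-hydroxy-8-methoxy-2,2-dimethyl-4H-1,3-benzodioxin-6-yl)-2,6,10-trimethyldodeca-6,10-dienoate, via tricarbonylchromium arene complex 21 (not isolated)
Conditions: 20 (1.3 equiv), THF (0.05 M, degassed), 50 °C, argon; then air, MeCN, rt
Reagents that add atoms: none
Why: Thermal loss of one CO from 20 lets the alkyne insert into the chromium–carbene bond so that its unsubstituted carbon bonds to the methoxy carbon (C3–C4) and the chain-bearing carbon becomes the new carbene centre, where CO insertion gives a chromium-bound dienylketene (C5–C6). The ketene carbon then bonds to C5 of the dioxin in a 6π electrocyclisation, the one ring closure of the step, forming the six-membered carbocycle (C6–C1); enolisation of the cyclohexadienone gives the phenol as its Cr(CO)3 complex 21, from which air releases 22. This is the Dötz benzannulation of alkenyl(alkoxy)carbene complexes with terminal alkynes, known for cyclic alpha-alkoxyalkenyl complexes such as the dihydropyranyl one and for skipped enynes that carry isoprenoid chains. No stereocentre is formed. The step needs regioselective insertion, secured by the size difference between the alkyne hydrogen and its CH2 substituent (larger group next to the CO-derived carbon), and phenol formation rather than cyclopentannulation, which alkenyl chromium complexes favour in THF near 50 °C. The trisubstituted alkenes, the ester, the ketal and the C2 centre are spectators under these neutral conditions, and the temperature is well below that at which 4H-1,3-dioxins undergo cycloreversion.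

Step 16
Reactants: 22 methyl (2S,6E,10E)-12-(5-hydroxy-8-methoxy-2,2-dimethyl-4H-1,3-benzodioxin-6-yl)-2,6,10-trimethyldodeca-6,10-dienoate
Product: 23 methyl (2S,6E,10E)-12-[2,4-dihydroxy-3-(hydroxymethyl)-5-methoxyphenyl]-2,6,10-trimethyldodeca-6,10-dienoate
Conditions: 1 M aq. HCl/THF (1:4), 0.02 M, 0 °C to rt, argon
Reagents that add atoms: none
Why: Acid-catalysed hydrolysis of the isopropylidene ketal of a salicyl alcohol, which opens in dilute acid at room temperature where the ester, the skipped diene and the ortho-allyl phenol should be stable.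

Step 17
Reactants: 23 methyl (2S,6E,10E)-12-[2,4-dihydroxy-3-(hydroxymethyl)-5-methoxyphenyl]-2,6,10-trimethyldodeca-6,10-dienoate
Product: 24 methyl (2S,6E,10E)-12-(3-formyl-2,4-dihydroxy-5-methoxyphenyl)-2,6,10-trimethyldodeca-6,10-dienoate
Conditions: activated MnO2, CH2Cl2, rt
Reagents that add atoms: none
Why: MnO2 oxidation of a salicyl (benzylic) alcohol to the salicylaldehyde, which is stabilised by hydrogen bonds to both ortho hydroxyls; the ring is a methoxyphenol, not a free hydroquinone, and should not be oxidised.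

Step 18
Reactants: 24 methyl (2S,6E,10E)-12-(3-formyl-2,4-dihydroxy-5-methoxyphenyl)-2,6,10-trimethyldodeca-6,10-dienoate
Product: 25 (2S,6E,10E)-12-(3-formyl-2,4-dihydroxy-5-methoxyphenyl)-2,6,10-trimethyldodeca-6,10-dienoic acid
Conditions: LiOH, THF/MeOH/H2O, rt, degassed; then 1 M HCl to pH 3
Reagents that add atoms: lithium hydroxide, [Li+].[OH-]
Why: Saponification of the methyl ester by acyl–oxygen cleavage without enolisation at C2; it is placed before the hydroquinone is set free because that would be air-sensitive in base.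

Step 19
Reactants: 25 (2S,6E,10E)-12-(3-formyl-2,4-dihydroxy-5-methoxyphenyl)-2,6,10-trimethyldodeca-6,10-dienoic acid
Product: 27 (2S,6E,10E)-12-(3-formyl-2,4,5-trihydroxyphenyl)-2,6,10-trimethyldodeca-6,10-dienoic acid, via formyl hydroxyquinone 26 (not isolated)
Conditions: (NH4)2Ce(NO3)6 (2.2 equiv), MeCN/H2O, 0 °C, 10 min; then aq. Na2S2O4, EtOAc, rt, argon
Reagents that add atoms: water, O
Why: Oxidative demethylation of the 4-methoxyphenol pair (C6–OH, C3–OMe) by tetravalent cerium, with water attack at C3 and loss of methanol, gives the hydroxyquinone, which dithionite reduces in the same flask to the hydroquinone (quinone reduction); prenylated methoxyphenols tolerate this oxidant at 0 °C, and the aldehyde, alkenes, acid and remote stereocentre are not involved.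

**Compound list**

1 | (2E,6E)-farnesol | CC(C)=CCC/C(C)=C/CC/C(C)=C/CO | starting material
2 | (2E,6E)-farnesyl acetate | CC(C)=CCC/C(C)=C/CC/C(C)=C/COC(C)=O | intermediate
3 | (2E,6E,10E)-12-hydroxy-3,7,11-trimethyldodeca-2,6,10-trien-1-yl acetate | OC/C(C)=C/CC/C(C)=C/CC/C(C)=C/COC(C)=O | intermediate
4 | (2E,6E,10E)-3,7,11-trimethyl-12-oxododeca-2,6,10-trien-1-yl acetate | O=C/C(C)=C/CC/C(C)=C/CC/C(C)=C/COC(C)=O | intermediate
5 | (2E,6E,10E)-12-(acetyloxy)-2,6,10-trimethyldodeca-2,6,10-trienoic acid | OC(=O)/C(C)=C/CC/C(C)=C/CC/C(C)=C/COC(C)=O | intermediate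
6 | (2S,6E,10E)-12-(acetyloxy)-2,6,10-trimethyldodeca-6,10-dienoic acid | CC(=O)OC/C=C(\C)CC/C=C(\C)CCC[C@H](C)C(=O)O | intermediate
7 | methyl (2S,6E,10E)-12-(acetyloxy)-2,6,10-trimethyldodeca-6,10-dienoate | CC(=O)OC/C=C(\C)CC/C=C(\C)CCC[C@H](C)C(=O)OC | intermediate
8 | methyl (2S,6E,10E)-12-hydroxy-2,6,10-trimethyldodeca-6,10-dienoate | OC/C=C(\C)CC/C=C(\C)CCC[C@H](C)C(=O)OC | intermediate
9 | methyl (2S,6E,10E)-12-bromo-2,6,10-trimethyldodeca-6,10-dienoate | BrC/C=C(\C)CC/C=C(\C)CCC[C@H](C)C(=O)OC | intermediate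
10 | trimethylsilylacetylene | C#C[Si](C)(C)C | starting material
11 | methyl (2S,6E,10E)-2,6,10-trimethyl-14-(trimethylsilyl)tetradeca-6,10-dien-13-ynoate | C[Si](C)(C)C#CC/C=C(\C)CC/C=C(\C)CCC[C@H](C)C(=O)OC | intermediate
12 | methyl (2S,6E,10E)-2,6,10-trimethyltetradeca-6,10-dien-13-ynoate | C#CC/C=C(\C)CC/C=C(\C)CCC[C@H](C)C(=O)OC | intermediate
13 | 2,2-dimethyl-1,3-dioxan-5-one | CC1(C)OCC(=O)CO1 | starting material
14 | 2,2-dimethyl-1,3-dioxan-5-ol | CC1(C)OCC(O)CO1 | intermediate
15 | 2,2-dimethyl-1,3-dioxan-5-yl 4-methylbenzenesulfonate | CC1(C)OCC(CO1)OS(=O)(=O)c1ccc(C)cc1 | intermediate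
16 | 2,2-dimethyl-4H-1,3-dioxin | CC1(C)OCC=CO1 | intermediate
17 | chromium hexacarbonyl Cr(CO)6 (zerovalent chromium) | O=C=[Cr](=C=O)(=C=O)(=C=O)(=C=O)=C=O | starting material
18 | 6-lithio-2,2-dimethyl-4H-1,3-dioxin | [Li]C1=CCOC(C)(C)O1 | intermediate
19 | lithium pentacarbonyl[(2,2-dimethyl-4H-1,3-dioxin-6-yl)(oxido)methylidene]chromate | [Li+].[O-]C(=[Cr](=C=O)(=C=O)(=C=O)(=C=O)=C=O)C1=CCOC(C)(C)O1 | intermediate
20 | pentacarbonyl[(2,2-dimethyl-4H-1,3-dioxin-6-yl)(methoxy)methylidene]chromium (zerovalent chromium) | COC(=[Cr](=C=O)(=C=O)(=C=O)(=C=O)=C=O)C1=CCOC(C)(C)O1 | intermediate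
21 | tricarbonylchromium complex of 22 (arene bound η6 to Cr(CO)3) | COc1cc(C/C=C(\C)CC/C=C(\C)CCC[C@H](C)C(=O)OC)c(O)c2COC(C)(C)Oc12.O=C=[Cr](=C=O)=C=O | intermediate
22 | methyl (2S,6E,10E)-12-(5-hydroxy-8-methoxy-2,2-dimethyl-4H-1,3-benzodioxin-6-yl)-2,6,10-trimethyldodeca-6,10-dienoate | COc1cc(C/C=C(\C)CC/C=C(\C)CCC[C@H](C)C(=O)OC)c(O)c2COC(C)(C)Oc12 | intermediate
23 | methyl (2S,6E,10E)-12-[2,4-dihydroxy-3-(hydroxymethyl)-5-methoxyphenyl]-2,6,10-trimethyldodeca-6,10-dienoate | COc1cc(C/C=C(\C)CC/C=C(\C)CCC[C@H](C)C(=O)OC)c(O)c(CO)c1O | intermediate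
24 | methyl (2S,6E,10E)-12-(3-formyl-2,4-dihydroxy-5-methoxyphenyl)-2,6,10-trimethyldodeca-6,10-dienoate | COc1cc(C/C=C(\C)CC/C=C(\C)CCC[C@H](C)C(=O)OC)c(O)c(C=O)c1O | intermediate
25 | (2S,6E,10E)-12-(3-formyl-2,4-dihydroxy-5-methoxyphenyl)-2,6,10-trimethyldodeca-6,10-dienoic acid | COc1cc(C/C=C(\C)CC/C=C(\C)CCC[C@H](C)C(=O)O)c(O)c(C=O)c1O | intermediate
26 | (2S,6E,10E)-12-(5-formyl-4-hydroxy-3,6-dioxocyclohexa-1,4-dien-1-yl)-2,6,10-trimethyldodeca-6,10-dienoic acid | O=CC1=C(O)C(=O)C=C(C/C=C(\C)CC/C=C(\C)CCC[C@H](C)C(=O)O)C1=O | intermediate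
27 | (2S,6E,10E)-12-(3-formyl-2,4,5-trihydroxyphenyl)-2,6,10-trimethyldodeca-6,10-dienoic acid (CNP0180353.1) | C/C(=C\Cc1cc(O)c(O)c(C=O)c1O)CC/C=C(\C)CCC[C@H](C)C(=O)O | target

**Count**

Total: 19 steps. Longest linear sequence: 15 steps (1–10, then 15–19, from farnesol); the carbene branch is 4 steps (11–14).

**Steps most likely to fail**

Step 15. The carbene 20 is untried. The alkyne may insert with the wrong orientation, the vinylketene may be diverted to cyclobutenone or five-ring products, or the dioxin may lose acetone by cycloreversion before the ring closes. The fallback makes the ring–chain bond by aryl C-allylation and sets the chromium chemistry aside; it sets out from 9 and comes back at 24. Commercial 1,2,4-trimethoxybenzene would be lithiated at the position between two methoxy groups (n-BuLi, TMEDA, THF, 0 °C) and formylated with DMF to 2,3,6-trimethoxybenzaldehyde F1. Excess BCl3 (CH2Cl2, −78 °C to rt) would cleave the two methoxy groups ortho to the formyl group by chelation and give 2,6-dihydroxy-3-methoxybenzaldehyde F2. Its sodium phenoxide (NaH, toluene, rt, a non-polar medium that favours C- over O-alkylation) would be alkylated by bromide 9 at the one ring position ortho to one hydroxyl and para to the other, giving 24, from which steps 18 and 19 follow.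

Step 19. The transient formyl hydroxyquinone 26 may be over-oxidised, may add water at its free ring position, or the tetravalent cerium may attack the chain alkenes before the reduction is done. The fallback separates the demethylation from the aldehyde; it sets out from 22 and comes back at 27. Phenol 22 would be oxidised with PhI(OAc)2 (MeCN/H2O, NaHCO3, 0 °C) to the quinone methyl (2S,6E,10E)-12-(2,2-dimethyl-5,8-dioxo-5,8-dihydro-4H-1,3-benzodioxin-6-yl)-2,6,10-trimethyldodeca-6,10-dienoate F3. Na2S2O4 would reduce it to the hydroquinone methyl (2S,6E,10E)-12-(5,8-dihydroxy-2,2-dimethyl-4H-1,3-benzodioxin-6-yl)-2,6,10-trimethyldodeca-6,10-dienoate F4. Both phenols would be silylated (TBSOTf, 2,6-lutidine, CH2Cl2) to methyl (2S,6E,10E)-12-[5,8-bis(tert-butyldimethylsilyloxy)-2,2-dimethyl-4H-1,3-benzodioxin-6-yl]-2,6,10-trimethyldodeca-6,10-dienoate F5. Dilute acid as in step 16 would open the ketal to methyl (2S,6E,10E)-12-[2,5-bis(tert-butyldimethylsilyloxy)-4-hydroxy-3-(hydroxymethyl)phenyl]-2,6,10-trimethyldodeca-6,10-dienoate F6, and MnO2 would give methyl (2S,6E,10E)-12-[2,5-bis(tert-butyldimethylsilyloxy)-3-formyl-4-hydroxyphenyl]-2,6,10-trimethyldodeca-6,10-dienoate F7. Degassed LiOH (THF/MeOH/H2O, then acid under argon) would finally cleave both aryl silyl ethers and the methyl ester to give 27, so that no formylquinone is ever formed.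

Step 16. The benzylic carbon, flanked by two ring oxygens, may ionise in acid to an ortho-quinone methide that oligomerises, and the free phenol may add to the neighbouring trisubstituted alkene (chroman closure). The fallback caps that phenol first, which blocks the chroman closure and one of the two quinone-methide pathways; it sets out from 22 and comes back at 25. Phenol 22 would be silylated (TBSOTf, 2,6-lutidine, CH2Cl2) to methyl (2S,6E,10E)-12-[5-(tert-butyldimethylsilyloxy)-8-methoxy-2,2-dimethyl-4H-1,3-benzodioxin-6-yl]-2,6,10-trimethyldodeca-6,10-dienoate F8. Ketal hydrolysis (AcOH/THF/H2O, 35 °C) would give methyl (2S,6E,10E)-12-[2-(tert-butyldimethylsilyloxy)-4-hydroxy-3-(hydroxymethyl)-5-methoxyphenyl]-2,6,10-trimethyldodeca-6,10-dienoate F9, which MnO2 would oxidise at once to methyl (2S,6E,10E)-12-[2-(tert-butyldimethylsilyloxy)-3-formyl-4-hydroxy-5-methoxyphenyl]-2,6,10-trimethyldodeca-6,10-dienoate F10. LiOH (THF/MeOH/H2O, degassed) would then remove the aryl silyl ether together with the methyl ester and give 25.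

**Further compounds**

F1 | step 15 | 2,3,6-trimethoxybenzaldehyde | COc1ccc(OC)c(C=O)c1OC
F2 | step 15 | 2,6-dihydroxy-3-methoxybenzaldehyde | COc1ccc(O)c(C=O)c1O
F3 | step 19 | methyl (2S,6E,10E)-12-(2,2-dimethyl-5,8-dioxo-5,8-dihydro-4H-1,3-benzodioxin-6-yl)-2,6,10-trimethyldodeca-6,10-dienoate | CC1(C)OCC2=C(O1)C(=O)C=C(C/C=C(\C)CC/C=C(\C)CCC[C@H](C)C(=O)OC)C2=O
F4 | step 19 | methyl (2S,6E,10E)-12-(5,8-dihydroxy-2,2-dimethyl-4H-1,3-benzodioxin-6-yl)-2,6,10-trimethyldodeca-6,10-dienoate | CC1(C)OCc2c(O)c(C/C=C(\C)CC/C=C(\C)CCC[C@H](C)C(=O)OC)cc(O)c2O1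
F5 | step 19 | methyl (2S,6E,10E)-12-[5,8-bis(tert-butyldimethylsilyloxy)-2,2-dimethyl-4H-1,3-benzodioxin-6-yl]-2,6,10-trimethyldodeca-6,10-dienoate | CC1(C)OCc2c(O[Si](C)(C)C(C)(C)C)c(C/C=C(\C)CC/C=C(\C)CCC[C@H](C)C(=O)OC)cc(O[Si](C)(C)C(C)(C)C)c2O1
F6 | step 19 | methyl (2S,6E,10E)-12-[2,5-bis(tert-butyldimethylsilyloxy)-4-hydroxy-3-(hydroxymethyl)phenyl]-2,6,10-trimethyldodeca-6,10-dienoate | OCc1c(O)c(O[Si](C)(C)C(C)(C)C)cc(C/C=C(\C)CC/C=C(\C)CCC[C@H](C)C(=O)OC)c1O[Si](C)(C)C(C)(C)C
F7 | step 19 | methyl (2S,6E,10E)-12-[2,5-bis(tert-butyldimethylsilyloxy)-3-formyl-4-hydroxyphenyl]-2,6,10-trimethyldodeca-6,10-dienoate | O=Cc1c(O)c(O[Si](C)(C)C(C)(C)C)cc(C/C=C(\C)CC/C=C(\C)CCC[C@H](C)C(=O)OC)c1O[Si](C)(C)C(C)(C)C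
F8 | step 16 | methyl (2S,6E,10E)-12-[5-(tert-butyldimethylsilyloxy)-8-methoxy-2,2-dimethyl-4H-1,3-benzodioxin-6-yl]-2,6,10-trimethyldodeca-6,10-dienoate | COc1cc(C/C=C(\C)CC/C=C(\C)CCC[C@H](C)C(=O)OC)c(O[Si](C)(C)C(C)(C)C)c2COC(C)(C)Oc12
F9 | step 16 | methyl (2S,6E,10E)-12-[2-(tert-butyldimethylsilyloxy)-4-hydroxy-3-(hydroxymethyl)-5-methoxyphenyl]-2,6,10-trimethyldodeca-6,10-dienoate | COc1cc(C/C=C(\C)CC/C=C(\C)CCC[C@H](C)C(=O)OC)c(O[Si](C)(C)C(C)(C)C)c(CO)c1O
F10 | step 16 | methyl (2S,6E,10E)-12-[2-(tert-butyldimethylsilyloxy)-3-formyl-4-hydroxy-5-methoxyphenyl]-2,6,10-trimethyldodeca-6,10-dienoate | COc1cc(C/C=C(\C)CC/C=C(\C)CCC[C@H](C)C(=O)OC)c(O[Si](C)(C)C(C)(C)C)c(C=O)c1O
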